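## Retrosynthetic overview

1. Rings B, C and D are cut in one move. Isopropenyl ⇐ C11 cation ⇐ 1,2-shift of C1 (C11→C10) ⇐ C3–C9 bond ⇐ opened 2,3-epoxide gives rings C and D. A retro hetero-Diels–Alder across C6–CH2 and C7–O gives ring B.
2. Two fragments remain. One is the achiral ortho-quinone methide of norflavesone (ring A). The other is (2R,3R)-2,3-epoxyhumula-6,9-diene, the only carrier of absolute configuration.
3. The 6,7-alkene of humulene is the most reactive one. The 2,3-epoxide is therefore reached from the (2R,3R,6R,7R)-diepoxide (double Shi epoxidation of achiral α-humulene) by site-selective removal of the 6,7-oxygen.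
4. Norflavesone ⇐ dearomatising tri-C-methylation ⇐ Friedel–Crafts acylation of phloroglucinol.
5. Ring order: A (from the arene) → B → C and D, the last three in the final flask.

Assumption: humulane numbering is used for all terpene carbons (ring C1H2–C2H=C3(CH3)–C4H2–C5H2–C6H=C7(CH3)–C8H2–C9H=C10H–C11(CH3)2–C1). β-Triketones are drawn as one enol tautomer. Target rings are A = triketone ring, B = dihydropyran, C = cycloheptane, D = cyclopentane. α-Humulene is taken as an affordable bulk terpene.

## Route

Step 1
Reactants: 1 phloroglucinol (benzene-1,3,5-triol); 2 isobutyryl chloride (2-methylpropanoyl chloride)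
Product: 3 phlorisobutyrophenone [2-methyl-1-(2,4,6-trihydroxyphenyl)propan-1-one]
Conditions: AlCl3 (4 equiv), CH2Cl2/MeNO2, 0 → 40 °C; aq. HCl
Reagents that add atoms: none
Why: Friedel–Crafts acylation of the very electron-rich symmetric arene stops after one C-acylation because the chelated aryl ketone–AlCl3 complex is deactivated; no stereocentre is formed.

Step 2
Reactants: 3 phlorisobutyrophenone
Product: 4 norflavesone [3,5-dihydroxy-4,6,6-trimethyl-2-(2-methylpropanoyl)cyclohexa-2,4-dien-1-one, enol form of the 4,4,6-trimethyl triketone]
Conditions: NaOMe (3.3 equiv), MeI (3.1 equiv), MeOH, 0 °C → reflux; aq. HCl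
Reagents that add atoms: iodomethane, CI
Why: Dearomatising C-alkylation of the phloroglucinol polyanion: soft MeI attacks ring carbon, two methyls build the quaternary C(CH3)2 that locks the β-triketone, and the third stops at the last ring CH when MeI is limited to three equivalents; the CH(CH3) carbon is enolised, so no stable stereocentre results.

Step 3
Reactants: 5 α-humulene [(2E,6E,9E)-humula-2,6,9-triene]
Product: 6 (2R,3R,6R,7R,9E)-2,3:6,7-diepoxyhumul-9-ene (both oxiranes trans, oxygen on the outer ring face)
Conditions: 1,2:4,5-di-O-isopropylidene-β-D-erythro-2,3-hexodiulo-2,6-pyranose (Shi ketone, C12H18O6, 0.5 equiv), Oxone (2KHSO5·KHSO4·K2SO4, 2.5 equiv KHSO5), K2CO3, Na2B4O7/Na2EDTA buffer pH 10.5, Bu4NHSO4 (cat.), MeCN/CH2(OMe)2, −10 → 0 °C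
Reagents that add atoms: potassium peroxymonosulfate (active part of Oxone), [K+].[O-]S(=O)(=O)OO
Why: Shi asymmetric epoxidation (chiral dioxirane, spiro transition state) is used twice in one flask: the E-trisubstituted alkenes react in the order 6,7 then 2,3 while the neopentyl-flanked 9,10-alkene is left, humulene's rapidly inverting planar chirality lets the D-fructose-derived catalyst take the (R,R) face of each alkene, the second oxidation is expected to be matched to the peripheral-attack preference of the ring, and the minor enantiomer is drained into separable diastereomers, so C2 (R) and C3 (R) are set here in high ee.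

Step 4
Reactants: 6 (2R,3R,6R,7R,9E)-2,3:6,7-diepoxyhumul-9-ene
Product: 7 (2R,3R,6E,9E)-2,3-epoxyhumula-6,9-diene
Conditions: WCl6 (1.0 equiv) + n-BuLi (2.0 equiv), THF, −78 °C → rt; then 6, 0 °C, stopped at partial conversion; AgNO3/SiO2 chromatography (recovered 6 and over-reduced 5 recycled)
Reagents that add atoms: none
Why: Sharpless-type epoxide deoxygenation by the tetravalent tungsten chloride made from WCl6 and n-BuLi is stereospecific with retention, so the E-6,7-alkene returns and the C6/C7 centres are erased; the reagent has to reach oxygen and the CH carbon of the oxirane, which is easier at C6 (flanked by C5H2–C4H2) than at C2 (next to the C1H2–C11(CH3)2 unit), and the non-acidic medium leaves the (2R,3R)-oxirane and the 9,10-alkene untouched.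

Step 5 (key step)
Reactants: 4 norflavesone; 7 (2R,3R,6E,9E)-2,3-epoxyhumula-6,9-diene
Product: 10 target CNP0510355.1 (2R,3R,6S,7R,9S,10R tetracycle), via ortho-quinone methide 8 (not isolated), via epoxy-hyperjapone A 9 (not isolated)
Conditions: 4 (1.5 equiv), Ag2O (1.5 equiv), TEMPO (2,2,6,6-tetramethylpiperidin-1-oxyl, 0.3 equiv), 4 Å MS, CH2Cl2, rt, dark; then p-TsOH·H2O (0.5 equiv), same flask, 0 °C → rt
Reagents that add atoms: none
Why: Proposed new method: a neutral oxidative hetero-Diels–Alder reaction and an epoxide-initiated transannular cation–olefin cascade, each a known reaction type on humulene-derived rings, are run here on the pre-formed epoxide and in one flask; Ag2O/TEMPO dehydrogenates 4 to 8, which adds suprafacially (O to the more substituted C7, CH2 to C6) to the outer face of the strained E-6,7-alkene of 7 in the crossed ring conformer held by the (2R,3R)-oxirane, the same "like" topicity that peracids show on the corresponding cycloadduct, giving the trans-fused 6S,7R centres of 9; acid is admitted only then (earlier the free 6,7-alkene would itself attack C3), so C3–O ionises, C9 of the E-9,10-alkene attacks C3 anti to oxygen (inversion at C3, C2–O untouched, trans C/D fusion, 9S), C1 migrates from C11 to C10 on the same face (Wagner–Meerwein ring contraction, 10R, isopropenyl trans to C8) and the C11 cation loses a methyl proton.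

## Compound list

1 | phloroglucinol | Oc1cc(O)cc(O)c1 | starting material
2 | isobutyryl chloride | CC(C)C(=O)Cl | starting material
3 | phlorisobutyrophenone | CC(C)C(=O)c1c(O)cc(O)cc1O | intermediate
4 | norflavesone (enol form) | CC(C)C(=O)C1=C(O)C(C)=C(O)C(C)(C)C1=O | intermediate
5 | α-humulene (all-E) | C/C1=C\CC(C)(C)/C=C/C/C(C)=C/CC1 | starting material
6 | (2R,3R,6R,7R,9E)-2,3:6,7-diepoxyhumul-9-ene | C[C@@]12CC[C@H]3O[C@]3(C)C/C=C/C(C)(C)C[C@H]1O2 | intermediate
7 | (2R,3R,6E,9E)-2,3-epoxyhumula-6,9-diene | C[C@@]12CC/C=C(\C)C/C=C/C(C)(C)C[C@H]1O2 | intermediate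
8 | ortho-quinone methide, 5-hydroxy-2,2-dimethyl-6-methylidene-4-(2-methylpropanoyl)cyclohex-4-ene-1,3-dione | C=C1C(=O)C(C)(C)C(=O)C(C(=O)C(C)C)=C1O | intermediate
9 | epoxy-hyperjapone A, (2R,3R,6S,7R,9E): ring A/B chroman-type adduct (O on C7, CH2 on C6, trans fusion) carrying the 2,3-oxirane and the 9,10-alkene in the eleven-membered ring | C[C@@]12CC[C@H]3CC4=C(O[C@]3(C)C/C=C/C(C)(C)C[C@H]1O2)C(C)(C)C(=O)C(C(=O)C(C)C)=C4O | intermediate
10 | CNP0510355.1, 6-6-7-5 tetracycle, (2R,3R,6S,7R,9S,10R): C2–OH cis to C3–CH3, trans C/D and trans B/C fusions, C10 isopropenyl cis to C9–H | C=C(C)[C@@H]1C[C@@H](O)[C@]2(C)CC[C@H]3CC4=C(O[C@]3(C)C[C@@H]12)C(C)(C)C(=O)C(C(=O)C(C)C)=C4O | target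

## Step count and risks

Total step count: 5 (two for ring A, two for the terpene epoxide, one for union and cascade).
Longest linear sequence: 3 steps (1 → 3 → 4 → 10, or 5 → 6 → 7 → 10).

**Step 5 (highest risk).**
- Facial selectivity of the cycloaddition on 7 is inferred, not known.
- Silver and nitroxyl residues may disturb the acid stage.
- Hydride shift or allylic-alcohol formation can compete with the cascade.

The fallback sets out from 3 and 7 and comes back at 9. It replaces oxidative generation of 8 by a condensative one and uncouples the two stages. Compound 3 is C-methylated with only two equivalents of MeI/NaOMe to 3,5-dihydroxy-6,6-dimethyl-2-(2-methylpropanoyl)cyclohexa-2,4-dien-1-one F1. F1, paraformaldehyde and 7 are heated together (NaOAc cat., 1,4-dioxane, 80 °C). Knoevenagel condensation then delivers 8 without silver or nitroxyl, and the cycloadduct 9 is isolated. Compound 9 is rearranged in a separate flask (BF3·OEt2, CH2Cl2, −78 °C) to 10.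

**Step 4.** The preference for the 6,7-oxirane rests on a steric argument only. A statistical mixture, chlorohydrins or full reduction to 5 are possible.

The fallback sets out from 4 and 5 and comes back at 9, bypassing 6 and 7. Compound 4 is oxidised (Ag2O, TEMPO) in the presence of 5. The cycloaddition itself then occupies the most reactive 6,7-alkene and gives (±)-hyperjapone A F2. F2 is submitted to the same Shi ketone/Oxone system to about 45% conversion as a kinetic resolution. Only the 6S,7R enantiomer exposes the catalyst-preferred face of its 2,3-alkene. This gives 9, which is separated from the unreacted enantiomer and treated with acid as in the second stage of step 5. The price is a 50% ceiling.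

**Step 3.** Risks are over-oxidation at C9=C10 and a second epoxidation that proves mismatched.

The fallback sets out from 5 and comes back at 6. It moves control of C2/C3 from the catalyst to the substrate. One equivalent of KHSO5 with the Shi ketone gives (6R,7R,2E,9E)-6,7-epoxyhumula-2,9-diene F3, which is purified. An achiral peracid (mCPBA, NaHCO3, CH2Cl2, 0 °C) then attacks the 2,3-alkene of F3 from the ring periphery under control of the existing oxirane, giving 6.

## Further compounds

F1 | step 5 | 3,5-dihydroxy-6,6-dimethyl-2-(2-methylpropanoyl)cyclohexa-2,4-dien-1-one | CC(C)C(=O)C1=C(O)C=C(O)C(C)(C)C1=O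
F2 | step 4 | (±)-hyperjapone A, drawn as the 6S,7R enantiomer that goes on to 9 | C/C1=C\CC(C)(C)/C=C/C[C@@]2(C)OC3=C(C[C@@H]2CC1)C(O)=C(C(=O)C(C)C)C(=O)C3(C)C
F3 | step 3 | (6R,7R,2E,9E)-6,7-epoxyhumula-2,9-diene | C/C1=C\CC(C)(C)/C=C/C[C@@]2(C)O[C@@H]2CC1
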